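## The problem

Numbering used throughout: chroman numbering for ring A and the pyran (O1, C2, C3, C4, C4a, C5–C8, C8a). The quinone is ring Q, with Q1 bonded to C3, carbonyls at Q2 and Q5, methoxy groups at Q3 and Q4, and hydrogen at Q6.

Target 24 is an isoflavan whose C3 aryl group is a 2,3-dimethoxy-1,4-benzoquinone. Ring A is fused to the dihydropyran through C4a and C8a and carries methoxy groups at C6 and C7 and a free hydroxyl at C8. The two carbocycles meet only at the sp3 carbon C3, so a synthesis has to make the Q1–C3 bond, the C4–C4a bond and the O1–C2 bond around a three-carbon chain. C3 (S) is the only stereocentre, so nothing in the molecule can relay to it and its configuration must come from a chiral catalyst or reagent. The two arms it distinguishes differ only in ending on oxygen (C2) or on carbon (C4) of ring A. C3 is benzylic to ring Q and would epimerise if C2 or C4 became a carbonyl, or under base once the quinone is present, so both neighbours must stay methylenes after C3 is set and the quinone must be released last. The quinone does not survive strong base, nucleophiles or reducing agents, and the C8 phenol is easily over-oxidised; the three oxygens at Q2, Q5 and C8 therefore travel as ethers distinct from the four methoxy groups. Ring A is substituted on every carbon except C5, and the bond to be made, C4–C4a, ends on the carbon next to C5. A C4a≡C5 aryne is thus the only aryne ring A can form, a carbanion at C4 held by the C3–C2–O1 tether can reach only C4a, and C5 then needs nothing but a proton.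

## Retrosynthesis

**24 to 22 (no skeletal bond cut).** The quinone is traced to hydroquinone 23 and this to the tribenzyl ether 22. Benzyl separates the three oxygens that must end as C=O or OH from the four that stay methoxy. An all-methyl precursor would demand an oxidative demethylation that has to choose between two electron-rich rings. The forward reaction needs only hydrogenolysis and a mild two-electron oxidation that touches the para-hydroquinone and not the lone C8 phenol.

**22 to 21 (C4–S).** A phenylsulfonyl group is added at C4. It makes C4 a carbanion site for the ring closure and leaves again by reductive cleavage of a benzylic C–S bond. A nitrile or ester at C4 would also stabilise the anion but would cost several steps to remove. Both C4 epimers of 21 serve, so the forward step asks only for clean C–S cleavage without elimination towards C3.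

**21 to 18 (C4–C4a, the key cut).** Opening the pyran at C4–C4a gives the acyclic bromo sulfone 18, one ring simpler. The bond is formed through the lithiated sulfone 19 and the aryne 20. The neighbouring cut O1–C2 would leave the harder C4–C4a bond still to be made. Making C4–C4a by Friedel–Crafts acylation would place a ketone next to C3 and invite epimerisation. The aryne closure keeps C4 at the methylene oxidation level. The bromine sits on C4a, where it also allows an ipso coupling if the aryne fails; the aryne itself would form equally from a leaving group at C5. The forward reaction must deprotonate the sulfone α-carbon and C5–H while sparing C3–H and the benzylic ether positions.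

**18 to 9 and 17 (Q1–C3).** Cutting the aryl–C3 bond divides the molecule into two halves of similar size and makes the stereocentre the product of a catalytic asymmetric conjugate arylation of alkenyl sulfone 9 with boronic acid 17. The sulfone serves twice, as the acceptor-activating group here and as the carbanion-stabilising group in the key step, so no functional group change lies between the two steps. Cutting C2–C3 or C3–C4 instead would mean alkylating an arylacetic acid derivative under auxiliary control and then adjusting oxidation levels. The forward reaction must control the face of a β-alkyl alkenyl sulfone and tolerate an ortho-alkoxy aryl group and an aryl bromide.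

**9 to 7 and 8, then 7 to 5 and 6 (C3=C4 and O1–C2).** The alkene of 9 is cut by cross-metathesis into allyl ether 7 and phenyl vinyl sulfone 8. The ether bond of 7 is cut into phenol 5 and allyl bromide 6. Both forward reactions are neutral or weakly basic, which matters because a γ-aryloxy alkenyl sulfone can lose its conjugation under base.

**5 to 1 (ring A).** The bromine of 5 is removed to give phenol 4, in which the hydroxyl directs bromination to its only free ortho position. Phenol 4 comes from benzaldehyde 2 through formate 3 by oxidative replacement of the formyl carbon by oxygen. Aldehyde 2 is the benzyl ether of commercial 1. The formyl group of 1 thus marks the carbon that becomes C8a, and its hydroxyl becomes the C8 oxygen.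

**17 to 10 (ring Q).** The boronic acid comes from bromide 14 by halogen–lithium exchange (aryllithium 15, borate 16). Bromide 14 comes from the symmetrical dibenzyl ether 13, whose two free positions are equivalent. Ether 13 comes from quinone 11 by reduction to hydroquinone 12 and benzylation, and 11 from commercial 2,3-dimethoxyphenol 10 by para-oxidation. The symmetry of 13 removes any regiochemical question from ring Q.

## Roads not taken

**Alternative 1:** Ring A is taken apart into three alkynes, cutting C4a–C8a, C5–C6 and C7–C8. In the forward sense CpCo(CO)2 would cyclotrimerise the diyne A2 (an ethynyl ether on O1 and a propargyl group on C3) with the diborylalkyne A3 to the bis-boronate A1.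
- Merits: three C–C bonds and two rings form in one step, the tether fixes the ring fusion, and the boryl groups mark C6 and C7 for oxygen. In bonds formed per step this road is better than the chosen one.
- Weak point, C8: A1 carries hydrogen at C8, because an oxygen there would require a 1,2-dialkoxyalkyne terminus. Two C–B oxidations, two methylations and a late C8 oxygenation must follow, at least four further steps.
- Weak point, the ynol ether: A2 has a hydrogen on C3, β to the ether oxygen. Such ethynyl ethers fragment thermally to a ketene and an alkene at the temperatures cobalt cyclotrimerisations need, which would destroy the stereocentre.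
- Weak point, C3: A2 must already hold the C3 stereocentre, so the stereochemical problem is only moved.
- Comparison: the chosen plan buys ring A with all four oxygens in place and makes a single bond to it. It gives up the convergence of A1 for a precursor (18) whose every group is already at its final oxidation level.

**Alternative 2:** The pyran is cut at C3–C4 and O1–C2. Base would release the ortho-quinone methide A7 from the sulfonylmethyl phenol A5. A chiral secondary amine would turn the arylacetaldehyde A6 into an enamine that attacks the methylene of A7, and the phenol oxygen would close onto the aldehyde to give lactol A4.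
- Merits: the ring and the stereocentre come from one metal-free catalytic step with no sulfone to install or remove and no strong base. In step count this road is better, probably by three or four steps.
- Weak point, C3: in A4 it is α to a masked aldehyde and α to an aryl group. It can racemise through the enamine under the very conditions that create it, and again during the ionic reduction needed to remove the C2 hydroxyl, where the oxocarbenium ion can lose H3.
- Weak point, the partners: the enamine of A6 is conjugated and hindered by the ortho benzyloxy group, and A7 is made less electrophilic by the C7 methoxy group para to its methylene.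
- Comparison: the chosen plan creates C3 between two methylene groups, β to a sulfone and never α to a carbonyl. The price is the sulfone detour of steps 5 and 12.

**Alternative 3:** Ring Q is cut into dimethyl squarate A10 and a two-carbon alkyne unit. The lithium acetylide of the 3-ethynylchroman A11 would add to A10 to give the hydroxycyclobutenone A9. Heating A9 would open it to an alkynylketene whose ketene carbon (future Q2) bonds to the alkyne carbon bearing C3 (future Q1), the hydroxyl hydrogen moving to Q6, to give the benzyl-protected quinone A8 (Moore rearrangement).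
- Merits: the quinone appears late with its substitution fixed by connectivity. No hydroquinone protecting groups and no ring Q boronic acid are needed, which would save steps 6 to 9. For ring Q alone this road is better than the chosen one.
- Weak point, scope: the key step neither closes the pyran nor sets C3. A11 would have to be made enantiopure by some other ring closure, so the central problem stays open.
- Weak point, thermolysis: it can partition between the quinone and an alkylidenecyclopentenedione.
- Weak point, endgame: the C8 benzyl group of A8 must be removed in the presence of the quinone, which hydrogenolysis reduces and Lewis acids endanger together with the methoxy groups.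
- Comparison: the chosen plan spends four routine steps on ring Q, but its key step solves the ring closure and its arylation step the stereocentre.

Key step: step 11

Assumption: (R,R)-Ph-bod, (1R,4R)-2,5-diphenylbicyclo[2.2.2]octa-2,5-diene, is written as the ligand of step 10 on the premise that it delivers the aryl group to the face of 9 that gives (S)-18. If the sense of induction on this substrate is the opposite, the (S,S) antipode is used and nothing else changes.

## Route

Step 1
Reactants: 1 2-hydroxy-3,4-dimethoxybenzaldehyde
Product: 2 2-benzyloxy-3,4-dimethoxybenzaldehyde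
Conditions: BnBr, K2CO3, DMF, 60 °C
Reagents that add atoms: benzyl bromide BrCc1ccccc1
Why: Williamson ether synthesis; the phenoxide is the only nucleophilic site and is alkylated at oxygen by the benzylic bromide.

Step 2
Reactants: 2 2-benzyloxy-3,4-dimethoxybenzaldehyde
Product: 4 2-benzyloxy-3,4-dimethoxyphenol, via aryl formate 3 (not isolated)
Conditions: mCPBA, CH2Cl2, 0 °C to rt; aq NaHCO3 wash; then K2CO3 (cat.), MeOH, rt
Reagents that add atoms: 3-chloroperoxybenzoic acid (mCPBA) O=C(OO)c1cccc(Cl)c1
Why: Baeyer–Villiger oxidation of an electron-rich benzaldehyde; with alkoxy groups ortho and para to the formyl group the aryl group migrates to give formate 3, which base-catalysed methanolysis cleaves to the phenol while the ethers stay untouched.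

Step 3
Reactants: 4 2-benzyloxy-3,4-dimethoxyphenol
Product: 5 2-benzyloxy-6-bromo-3,4-dimethoxyphenol
Conditions: NBS (1.0 equiv), i-Pr2NH (10 mol %), CH2Cl2, 0 °C
Reagents that add atoms: N-bromosuccinimide BrN1C(=O)CCC1=O
Why: Electrophilic aromatic bromination under amine-catalysed ortho-selective conditions; the free hydroxyl is the strongest donor, its para position is blocked by methoxy, and its only open ortho position (C6, also para to the C3 methoxy group) is attacked in preference to C5, which is meta to the hydroxyl.

Step 4
Reactants: 5 2-benzyloxy-6-bromo-3,4-dimethoxyphenol; 6 allyl bromide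
Product: 7 2-allyloxy-1-benzyloxy-3-bromo-5,6-dimethoxybenzene
Conditions: K2CO3, DMF, rt
Reagents that add atoms: none
Why: Williamson O-allylation of the phenoxide; both ortho positions are substituted and the temperature is low, so no Claisen rearrangement can follow.

Step 5
Reactants: 7 2-allyloxy-1-benzyloxy-3-bromo-5,6-dimethoxybenzene; 8 phenyl vinyl sulfone
Product: 9 (E)-3-(2-benzyloxy-6-bromo-3,4-dimethoxyphenoxy)prop-1-enyl phenyl sulfone
Conditions: second-generation Grubbs catalyst RuCl2(=CHPh)(PCy3)(H2IMes) (5 mol %), 8 (2.5 equiv), CH2Cl2, 40 °C
Reagents that add atoms: none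
Why: Olefin cross-metathesis of a terminal alkene with an electron-poor vinyl sulfone that does not homodimerise; loss of ethene drives the reaction and the conjugated product should form as the (E)-isomer, with aryl bromide and ethers inert to the ruthenium carbene.

Step 6
Reactants: 10 2,3-dimethoxyphenol
Product: 11 2,3-dimethoxy-1,4-benzoquinone
Conditions: (KSO3)2NO (2.2 equiv), KH2PO4 buffer, H2O/acetone, rt
Reagents that add atoms: potassium nitrosodisulfonate (KSO3)2NO [K+].[K+].[O]N(S(=O)(=O)[O-])S(=O)(=O)[O-]
Why: Teuber oxidation; the nitroxyl radical salt oxidises a phenol with a free para position to the para-quinone, so the fourth oxygen of ring Q enters para to the hydroxyl.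

Step 7
Reactants: 11 2,3-dimethoxy-1,4-benzoquinone
Product: 13 1,4-dibenzyloxy-2,3-dimethoxybenzene, via hydroquinone 12 (not isolated)
Conditions: Na2S2O4, EtOAc/H2O, rt; organic phase dried and concentrated under argon; then BnBr, K2CO3, DMF, 60 °C
Reagents that add atoms: benzyl bromide BrCc1ccccc1
Why: Dithionite reduces the quinone to hydroquinone 12, whose two phenoxides are benzylated (Williamson ether synthesis); exclusion of air prevents re-oxidation.

Step 8
Reactants: 13 1,4-dibenzyloxy-2,3-dimethoxybenzene
Product: 14 1-bromo-2,5-dibenzyloxy-3,4-dimethoxybenzene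
Conditions: NBS (1.0 equiv), MeCN, 0 °C to rt, dark
Reagents that add atoms: N-bromosuccinimide BrN1C(=O)CCC1=O
Why: Electrophilic aromatic bromination of a tetraalkoxybenzene whose two open positions are equivalent; the first bromine deactivates the ring against a second, and a polar solvent in the dark suppresses benzylic radical bromination.

Step 9
Reactants: 14 1-bromo-2,5-dibenzyloxy-3,4-dimethoxybenzene
Product: 17 (2,5-dibenzyloxy-3,4-dimethoxyphenyl)boronic acid, via aryllithium 15 (not isolated), via lithium triisopropoxyborate 16 (not isolated)
Conditions: n-BuLi, THF, −78 °C; B(Oi-Pr)3, −78 °C to rt; 1 M HCl, 0 °C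
Reagents that add atoms: triisopropyl borate CC(C)OB(OC(C)C)OC(C)C; water O
Why: Bromine–lithium exchange at −78 °C outruns deprotonation of the benzylic ether positions; aryllithium 15 is trapped by the borate ester as ate complex 16, which brief mild acid hydrolyses to the boronic acid (lithiation–borylation).

Step 10
Reactants: 9 (E)-3-(2-benzyloxy-6-bromo-3,4-dimethoxyphenoxy)prop-1-enyl phenyl sulfone; 17 (2,5-dibenzyloxy-3,4-dimethoxyphenyl)boronic acid
Product: 18 (S)-1-benzyloxy-3-bromo-2-[2-(2,5-dibenzyloxy-3,4-dimethoxyphenyl)-3-(phenylsulfonyl)propoxy]-5,6-dimethoxybenzene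
Conditions: [RhCl(C2H4)2]2 (2.5 mol %), (R,R)-Ph-bod (5.5 mol %), 17 (2.5 equiv), aq KOH (0.2 equiv), 1,4-dioxane/H2O (10:1), 40 °C
Reagents that add atoms: none
Why: Rhodium-catalysed asymmetric 1,4-addition of an arylboronic acid to an alkenyl sulfone (Hayashi–Miyaura reaction); the aryl group passes from boron to monovalent rhodium, adds to the β-carbon (future C3), and water protonates the α-sulfonyl alkylrhodium, while the C2-symmetric diene shields one face of the bound alkene and so sets C3 as (S).

Step 11
Reactants: 18 (S)-1-benzyloxy-3-bromo-2-[2-(2,5-dibenzyloxy-3,4-dimethoxyphenyl)-3-(phenylsulfonyl)propoxy]-5,6-dimethoxybenzene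
Product: 21 (3S)-8-benzyloxy-3-(2,5-dibenzyloxy-3,4-dimethoxyphenyl)-6,7-dimethoxy-4-(phenylsulfonyl)chroman (both C4 epimers), via lithiated sulfone 19 (not isolated), via aryne carbanion 20 (not isolated)
Conditions: LiTMP (4 equiv), THF, −78 °C to 0 °C; aq NH4Cl
Reagents that add atoms: none
Why: LiTMP first removes a proton from the CH2 group next to sulfur, the most acidic C–H of 18, giving 19, and then the only hydrogen of ring A, H5, which lies ortho to bromine and to the C6 methoxy group; loss of LiBr opens the C4a≡C5 aryne 20. The tethered sulfonyl carbanion adds to C4a, forming the C4–C4a bond, and the aryl anion left at C5 is protonated by tetramethylpiperidine or by the now doubly activated C4–H, so that aqueous NH4Cl should return 21. The closest known reaction type is the ring closure of nitrile-, ester- and sulfone-stabilised carbanions onto arynes generated from halobenzenes with alkali-metal amides. The pyran ring (O1, C2, C3, C4, C4a, C8a) closes in the 6-exo-dig mode with respect to the aryne triple bond. C4 becomes a stereocentre without control and both epimers are accepted, since step 12 turns C4 into a methylene group. The step needs site selectivity in deprotonation and regioselectivity on the aryne: ring A offers a single hydrogen and hence a single aryne, the four-atom tether can reach only C4a, and the C6 methoxy group polarises the triple bond so that charge builds up at C5. C3 keeps its configuration because its hydrogen is far less acidic than the α-sulfonyl hydrogens and a second deprotonation next to the carbanion is disfavoured. The hindered amide neither adds to the aryne nor reduces it, which is why it is preferred to lithium diisopropylamide.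

Step 12
Reactants: 21 (3S)-8-benzyloxy-3-(2,5-dibenzyloxy-3,4-dimethoxyphenyl)-6,7-dimethoxy-4-(phenylsulfonyl)chroman (both C4 epimers)
Product: 22 (3S)-8-benzyloxy-3-(2,5-dibenzyloxy-3,4-dimethoxyphenyl)-6,7-dimethoxychroman
Conditions: Mg turnings (excess), MeOH/THF, rt to 50 °C
Reagents that add atoms: none
Why: Reductive desulfonylation by electron transfer from magnesium; the benzylic C4–S bond of the sulfone radical anion breaks to benzenesulfinate and a benzylic radical that is reduced and protonated by methanol, so both C4 epimers converge on one compound while the benzyl ethers and C3 are not involved.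

Step 13
Reactants: 22 (3S)-8-benzyloxy-3-(2,5-dibenzyloxy-3,4-dimethoxyphenyl)-6,7-dimethoxychroman
Product: 24 5-[(3S)-8-hydroxy-6,7-dimethoxychroman-3-yl]-2,3-dimethoxy-1,4-benzoquinone, via hydroquinone 23 (not isolated)
Conditions: H2 (1 atm), Pd/C, EtOAc, rt; filtration through Celite under argon; then Ag2O, Na2SO4, rt
Reagents that add atoms: none
Why: Hydrogenolysis cleaves the three aryl benzyl ethers to hydroquinone 23; Ag2O, a mild two-electron oxidant, converts only the para-hydroquinone of ring Q into the quinone because the C8 phenol has no hydroxyl partner, and the neutral conditions leave C3 untouched.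

## Compound list

1 | 2-hydroxy-3,4-dimethoxybenzaldehyde | COc1ccc(C=O)c(O)c1OC | starting material
2 | 2-benzyloxy-3,4-dimethoxybenzaldehyde | COc1ccc(C=O)c(OCc2ccccc2)c1OC | intermediate
3 | 2-benzyloxy-3,4-dimethoxyphenyl formate (not isolated) | COc1ccc(OC=O)c(OCc2ccccc2)c1OC | intermediate
4 | 2-benzyloxy-3,4-dimethoxyphenol | COc1ccc(O)c(OCc2ccccc2)c1OC | intermediate
5 | 2-benzyloxy-6-bromo-3,4-dimethoxyphenol | COc1cc(Br)c(O)c(OCc2ccccc2)c1OC | intermediate
6 | allyl bromide (3-bromoprop-1-ene) | C=CCBr | starting material
7 | 2-allyloxy-1-benzyloxy-3-bromo-5,6-dimethoxybenzene | COc1cc(Br)c(OCC=C)c(OCc2ccccc2)c1OC | intermediate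
8 | phenyl vinyl sulfone | C=CS(=O)(=O)c1ccccc1 | starting material
9 | (E)-3-(2-benzyloxy-6-bromo-3,4-dimethoxyphenoxy)prop-1-enyl phenyl sulfone | COc1cc(Br)c(OC/C=C/S(=O)(=O)c2ccccc2)c(OCc2ccccc2)c1OC | intermediate
10 | 2,3-dimethoxyphenol | COc1cccc(O)c1OC | starting material
11 | 2,3-dimethoxy-1,4-benzoquinone | COC1=C(OC)C(=O)C=CC1=O | intermediate
12 | 2,3-dimethoxybenzene-1,4-diol (not isolated) | COc1c(O)ccc(O)c1OC | intermediate
13 | 1,4-dibenzyloxy-2,3-dimethoxybenzene | COc1c(OCc2ccccc2)ccc(OCc2ccccc2)c1OC | intermediate
14 | 1-bromo-2,5-dibenzyloxy-3,4-dimethoxybenzene | COc1c(OC)c(OCc2ccccc2)cc(Br)c1OCc1ccccc1 | intermediate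
15 | (2,5-dibenzyloxy-3,4-dimethoxyphenyl)lithium (not isolated) | COc1c(OC)c(OCc2ccccc2)cc([Li])c1OCc1ccccc1 | intermediate
16 | lithium (2,5-dibenzyloxy-3,4-dimethoxyphenyl)triisopropoxyborate (not isolated) | [Li+].COc1c(OC)c(OCc2ccccc2)cc([B-](OC(C)C)(OC(C)C)OC(C)C)c1OCc1ccccc1 | intermediate
17 | (2,5-dibenzyloxy-3,4-dimethoxyphenyl)boronic acid | COc1c(OC)c(OCc2ccccc2)cc(B(O)O)c1OCc1ccccc1 | intermediate
18 | (S)-1-benzyloxy-3-bromo-2-[2-(2,5-dibenzyloxy-3,4-dimethoxyphenyl)-3-(phenylsulfonyl)propoxy]-5,6-dimethoxybenzene | COc1c(OC)c(OCc2ccccc2)cc([C@H](CS(=O)(=O)c2ccccc2)COc2c(Br)cc(OC)c(OC)c2OCc2ccccc2)c1OCc1ccccc1 | intermediate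
19 | [(2S)-3-(2-benzyloxy-6-bromo-3,4-dimethoxyphenoxy)-2-(2,5-dibenzyloxy-3,4-dimethoxyphenyl)-1-(phenylsulfonyl)propyl]lithium (not isolated) | COc1c(OC)c(OCc2ccccc2)cc([C@H](C([Li])S(=O)(=O)c2ccccc2)COc2c(Br)cc(OC)c(OC)c2OCc2ccccc2)c1OCc1ccccc1 | intermediate
20 | [(2S)-3-(2-benzyloxy-3,4-dimethoxy-5,6-didehydrophenoxy)-2-(2,5-dibenzyloxy-3,4-dimethoxyphenyl)-1-(phenylsulfonyl)propyl]lithium, the C4a≡C5 aryne (not isolated) | COc1c(OC)c(OCc2ccccc2)cc([C@H](C([Li])S(=O)(=O)c2ccccc2)COC2=C(OCc3ccccc3)C(OC)=C(OC)C#C2)c1OCc1ccccc1 | intermediate
21 | (3S)-8-benzyloxy-3-(2,5-dibenzyloxy-3,4-dimethoxyphenyl)-6,7-dimethoxy-4-(phenylsulfonyl)chroman (both C4 epimers) | COc1c(OC)c(OCc2ccccc2)cc([C@H]2COc3c(cc(OC)c(OC)c3OCc3ccccc3)C2S(=O)(=O)c2ccccc2)c1OCc1ccccc1 | intermediate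
22 | (3S)-8-benzyloxy-3-(2,5-dibenzyloxy-3,4-dimethoxyphenyl)-6,7-dimethoxychroman | COc1c(OC)c(OCc2ccccc2)cc([C@H]2COc3c(cc(OC)c(OC)c3OCc3ccccc3)C2)c1OCc1ccccc1 | intermediate
23 | (3S)-3-(2,5-dihydroxy-3,4-dimethoxyphenyl)-6,7-dimethoxychroman-8-ol (not isolated) | COc1c(OC)c(O)cc([C@H]2COc3c(cc(OC)c(OC)c3O)C2)c1O | intermediate
24 | 5-[(3S)-8-hydroxy-6,7-dimethoxychroman-3-yl]-2,3-dimethoxy-1,4-benzoquinone (CNP0269725.1) | COC1=C(OC)C(=O)C([C@H]2COc3c(cc(OC)c(OC)c3O)C2)=CC1=O | target

## Step count and risk

Total step count: 13. Longest linear sequence: 9 steps (steps 1 to 5 and 10 to 13, from 1). The ring Q branch (steps 6 to 9) joins at step 10.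

**Step 11 (key step).** The excess amide may remove a benzylic proton of one of the three benzyl ethers and trigger a Wittig rearrangement. It may also remove H3 with expulsion of the ring A phenoxide across C2–C3, which would erase the stereocentre. The sulfonyl carbanion may displace the same phenoxide in a three-membered ring closure before the aryne has formed. All three compete because aryne formation needs warming above −78 °C while the carbanion is already present. Fallback, from 18 back to 21: palladium-catalysed intramolecular α-arylation of the sulfone (Pd(OAc)2, a bulky dialkylbiarylphosphine, NaOt-Bu, toluene, 90 °C). Zerovalent palladium inserts into the C4a–Br bond, the sulfonyl carbanion binds to palladium, and reductive elimination makes the same C4–C4a bond without an aryne or a lithium amide. This is why the bromine is kept on C4a. The fallback makes no new compound (F0).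

**Step 10.** The hydroxide needed to start the catalyst may move the double bond of 9 out of conjugation with the sulfone, towards the enol ether. The ortho-alkoxy boronic acid may lose boron to water before it transmetalates. The ortho substituent may also lower facial selectivity. Fallback, from 14 back to 18, with the stereocentre made by enzymatic desymmetrisation:
- Bromide 14 is coupled with diethyl malonate (Pd2(dba)3, P(t-Bu)3, K3PO4, toluene, 70 °C) to diethyl 2-(2,5-dibenzyloxy-3,4-dimethoxyphenyl)malonate F1.
- LiAlH4 in THF reduces it to 2-(2,5-dibenzyloxy-3,4-dimethoxyphenyl)propane-1,3-diol F2.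
- Lipase-catalysed mono-acetylation with vinyl acetate (Pseudomonas cepacia lipase) differentiates the enantiotopic hydroxymethyl groups and should give (S)-2-(2,5-dibenzyloxy-3,4-dimethoxyphenyl)-3-hydroxypropyl acetate F3.
- Mitsunobu etherification of the free hydroxyl with phenol 5 (PPh3, diisopropyl azodicarboxylate, THF) gives (S)-3-(2-benzyloxy-6-bromo-3,4-dimethoxyphenoxy)-2-(2,5-dibenzyloxy-3,4-dimethoxyphenyl)propyl acetate F4.
- Methanolysis (K2CO3, MeOH) gives (R)-3-(2-benzyloxy-6-bromo-3,4-dimethoxyphenoxy)-2-(2,5-dibenzyloxy-3,4-dimethoxyphenyl)propan-1-ol F5.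
- Mesylation (MsCl, Et3N) gives (S)-3-(2-benzyloxy-6-bromo-3,4-dimethoxyphenoxy)-2-(2,5-dibenzyloxy-3,4-dimethoxyphenyl)propyl methanesulfonate F6.
- Displacement with PhSO2Na in DMF gives 18.

If the enzyme delivers the antipodal mono-acetate, the sulfone is put on the free arm first and the aryl ether on the other arm second, which again leads to (S)-18.

**Step 5.** Ruthenium hydride species formed from the catalyst may shift the allyl ether double bond to the propenyl ether, and turnover with the electron-poor sulfone may be slow, so that self-metathesis of 7 competes. Fallback, from 5 back to 9, building the alkene by olefination: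
- Alkylation of 5 with bromoacetaldehyde diethyl acetal (K2CO3, DMF, 90 °C) gives 1-benzyloxy-3-bromo-2-(2,2-diethoxyethoxy)-5,6-dimethoxybenzene F7.
- Aqueous HCl in THF releases (2-benzyloxy-6-bromo-3,4-dimethoxyphenoxy)acetaldehyde F8.
- Horner–Wadsworth–Emmons reaction with diethyl (phenylsulfonyl)methylphosphonate under Masamune–Roush conditions (LiCl, DBU, MeCN) gives (E)-9.

**Step 12.** Mg(OMe)2 accumulates as the reaction proceeds. It may cause loss of benzenesulfinate across C3–C4 before electron transfer occurs, giving an achiral chromene and thereby destroying the stereocentre. Fallback, from 21 to 23 and on to 24: lithium naphthalenide in THF at −78 °C, added until the green colour persists, cleaves the C4–S bond and the three benzyl ethers in one electron-transfer operation at a temperature where base-induced elimination is slow. Acidification under argon gives hydroquinone 23, which is oxidised with Ag2O as in step 13. The fallback makes no new compound (F0).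

## Further compounds

F0 | step 11 | none | none
F1 | step 10 | diethyl 2-(2,5-dibenzyloxy-3,4-dimethoxyphenyl)malonate | CCOC(=O)C(C(=O)OCC)c1cc(OCc2ccccc2)c(OC)c(OC)c1OCc1ccccc1
F2 | step 10 | 2-(2,5-dibenzyloxy-3,4-dimethoxyphenyl)propane-1,3-diol | OCC(CO)c1cc(OCc2ccccc2)c(OC)c(OC)c1OCc1ccccc1
F3 | step 10 | (S)-2-(2,5-dibenzyloxy-3,4-dimethoxyphenyl)-3-hydroxypropyl acetate | COc1c(OC)c(OCc2ccccc2)cc([C@H](COC(C)=O)CO)c1OCc1ccccc1
F4 | step 10 | (S)-3-(2-benzyloxy-6-bromo-3,4-dimethoxyphenoxy)-2-(2,5-dibenzyloxy-3,4-dimethoxyphenyl)propyl acetate | COc1c(OC)c(OCc2ccccc2)cc([C@H](COC(C)=O)COc2c(Br)cc(OC)c(OC)c2OCc2ccccc2)c1OCc1ccccc1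
F5 | step 10 | (R)-3-(2-benzyloxy-6-bromo-3,4-dimethoxyphenoxy)-2-(2,5-dibenzyloxy-3,4-dimethoxyphenyl)propan-1-ol | COc1c(OC)c(OCc2ccccc2)cc([C@H](CO)COc2c(Br)cc(OC)c(OC)c2OCc2ccccc2)c1OCc1ccccc1
F6 | step 10 | (S)-3-(2-benzyloxy-6-bromo-3,4-dimethoxyphenoxy)-2-(2,5-dibenzyloxy-3,4-dimethoxyphenyl)propyl methanesulfonate | COc1c(OC)c(OCc2ccccc2)cc([C@H](COS(C)(=O)=O)COc2c(Br)cc(OC)c(OC)c2OCc2ccccc2)c1OCc1ccccc1
F7 | step 5 | 1-benzyloxy-3-bromo-2-(2,2-diethoxyethoxy)-5,6-dimethoxybenzene | CCOC(COc1c(Br)cc(OC)c(OC)c1OCc1ccccc1)OCC
F8 | step 5 | (2-benzyloxy-6-bromo-3,4-dimethoxyphenoxy)acetaldehyde | O=CCOc1c(Br)cc(OC)c(OC)c1OCc1ccccc1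
F0 | step 12 | none | none
A1 | alternative 1 | (3S)-3-(2,5-dibenzyloxy-3,4-dimethoxyphenyl)-6,7-bis(4,4,5,5-tetramethyl-1,3,2-dioxaborolan-2-yl)chroman | COc1c(OC)c(OCc2ccccc2)cc([C@H]2COc3cc(B4OC(C)(C)C(C)(C)O4)c(B4OC(C)(C)C(C)(C)O4)cc3C2)c1OCc1ccccc1
A2 | alternative 1 | (S)-1,4-dibenzyloxy-5-[1-(ethynyloxy)pent-4-yn-2-yl]-2,3-dimethoxybenzene | COc1c(OC)c(OCc2ccccc2)cc([C@H](CC#C)COC#C)c1OCc1ccccc1
A3 | alternative 1 | 1,2-bis(4,4,5,5-tetramethyl-1,3,2-dioxaborolan-2-yl)ethyne | CC1(C)OB(C#CB2OC(C)(C)C(C)(C)O2)OC1(C)C
A4 | alternative 2 | (3S)-8-benzyloxy-3-(2,5-dibenzyloxy-3,4-dimethoxyphenyl)-6,7-dimethoxychroman-2-ol (both C2 epimers) | COc1c(OC)c(OCc2ccccc2)cc([C@H]2C(O)Oc3c(cc(OC)c(OC)c3OCc3ccccc3)C2)c1OCc1ccccc1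
A5 | alternative 2 | 2-benzyloxy-3,4-dimethoxy-6-[(phenylsulfonyl)methyl]phenol | COc1cc(CS(=O)(=O)c2ccccc2)c(O)c(OCc2ccccc2)c1OC
A6 | alternative 2 | (2,5-dibenzyloxy-3,4-dimethoxyphenyl)acetaldehyde | COc1c(OC)c(OCc2ccccc2)cc(CC=O)c1OCc1ccccc1
A7 | alternative 2 | 2-benzyloxy-3,4-dimethoxy-6-methylidenecyclohexa-2,4-dien-1-one | C=C1C=C(OC)C(OC)=C(OCc2ccccc2)C1=O
A8 | alternative 3 | 5-[(3S)-8-benzyloxy-6,7-dimethoxychroman-3-yl]-2,3-dimethoxy-1,4-benzoquinone | COC1=C(OC)C(=O)C([C@H]2COc3c(cc(OC)c(OC)c3OCc3ccccc3)C2)=CC1=O
A9 | alternative 3 | 4-{[(3S)-8-benzyloxy-6,7-dimethoxychroman-3-yl]ethynyl}-4-hydroxy-2,3-dimethoxycyclobut-2-en-1-one (both carbinol epimers) | COC1=C(OC)C(O)(C#C[C@H]2COc3c(cc(OC)c(OC)c3OCc3ccccc3)C2)C1=O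
A10 | alternative 3 | dimethyl squarate (3,4-dimethoxycyclobut-3-ene-1,2-dione) | COC1=C(OC)C(=O)C1=O
A11 | alternative 3 | (3S)-8-benzyloxy-3-ethynyl-6,7-dimethoxychroman | C#C[C@H]1COc2c(cc(OC)c(OC)c2OCc2ccccc2)C1
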